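Conventions: atom numbers follow the target. Ring A (the carbocycle) is C1, C5, C6, C7, C8, C9, C10. Ring B (the lactone) is O, C12, C11 with the exocyclic C13, fused at C6–C7. The side chain is C2 (ketone), C3, C4 (carbinol) and its methyl. The "lower" face of ring A is the face that carries the C6–O and C7–C11 bonds; the other is the "upper" face.

## Analysis of the target

The target is a cis-fused bicycle: a cycloheptane (ring A) fused at C6–C7 to an α-methylene-γ-butyrolactone (ring B), with a (3S)-3-hydroxybutanoyl chain and a hydroxyl on C1 and an (R)-2-methylbutanoate on the C5 oxygen. Ring A carries six stereocentres (C1 S, C5 S, C6 R, C7 S, C9 R, C10 S). The C10 methyl and the C1 hydroxyl lie on the lower face with the lactone; the C9 hydroxyl, the C5 acyloxy group and the C1 side chain lie on the upper face. C5–O/C6–O, C9–O/C10–Me and C1–OH/C5–O are therefore each trans. C4 (S) in the chain and the (R) centre of the acyl group are independent of the ring and are best taken from the chiral pool. The sensitive groups are the α-methylene lactone (a Michael acceptor), the tertiary α-ketol C1–C2 (acyloin shift), the β-hydroxy ketone C2–C4 (retro-aldol, dehydration) and an ester next to a free tertiary hydroxyl (acyl migration); they dictate a mild, late unmasking. The difficulty is a contiguous array of six stereocentres on a conformationally mobile seven-membered ring. The fully substituted carbinol C1 is flanked by two stereocentres of opposite facial sense (C5–O upper, C10–Me lower), and three hydroxyls have to be told apart. The strategy rests on one feature: the oxygens on C6 and C9 are 1,4 across C7–C8, and C1, at the ketone oxidation level, lies on the mirror plane that relates C6 to C9 and C5 to C10. A meso endoperoxide of a C1-ketal cycloheptadiene thus holds ring A with both oxygens in place. Cleaving its O–O bond enantioselectively gives a C9 enone with the C6 hydroxyl, which activates C7, C10 and later C5 and C1 in turn.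

## Retrosynthetic reasoning

The last operations only uncover what is in place. Target 32 is silyl ether 31 without its C4 silyl group. The C11=C13 bond of 31 is cut back to a carboxyl group on C11 (acid 30, from benzyl ester 29). A carboxy lactone can be turned into the methylene lactone under near-neutral conditions at the very end, when enolate chemistry on the lactone is no longer possible beside the C2 ketone. The same hydrogenolysis that frees the acid also frees the C9 hydroxyl.

The C2 carbonyl of 29 is traced to the 1,1-disubstituted alkene of 28 (oxidative cleavage of C2=CH2), and the C5–O acyl bond to diol 26 and acid 27. A secondary hydroxyl beside a tertiary one can be acylated selectively, and the alkene is an inert form of the ketone while C1 is built.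

The C1–C2 bond is cut next: 26 comes from α-hydroxy ketone 19 and alkenylmagnesium reagent 25. C1 is the carbonyl carbon that the ring has carried from the start, so it is the natural electrophile. The nucleophile is a small sp2 carbon that brings C3, C4 (S) and the methyl from (S)-propylene oxide 20 through 22, 23 and 24. The forward step has to deliver the chain on the upper face, cis to the C5 oxygen; this is the least secure stereocentre of the route.

The C5–O bond of 19 is cut to ketone 18 (hydroxylation of the C1 enolate). With the methyl already on C10, kinetic enolisation can only go towards the C5 methylene, and the lactone screens the lower face of C5.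

Ketone 18 comes from ketal 17, and the C9 ether from alcohol 16. The C9 oxygen of the target is trans to the C10 methyl and to the lactone, the opposite of what hydride delivery to ketone 13 from its open face gives (alcohol 14). The disconnection therefore includes an inversion (14 to 16 through ester 15). C9 has to be an alcohol before the ketal is opened, or C9 and C1 would form a 1,3-diketone around C10.

Ring B is cut at C7–C11: keto lactone 13 comes from malonate 12 by intramolecular conjugate addition, and 12 from alcohol 10 and half-ester 11. The two-atom tether from the C6 oxygen can only reach the face of C7 on which that oxygen sits, so the cis fusion is built in, and the extra carboxyl on C11 is the later handle for C13.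

The C10–CH3 bond is cut while C9 is still an enone carbonyl (10 from 8 through 9, 8 from 7). In the enone C10 is the only enolisable position, whereas after ring B is closed C8 would compete.

Hydroxy enone 7 is cut back to meso endoperoxide 6 by reforming the O–O bond. Forward, a chiral base removes one of the two enantiotopic bridgehead hydrogens; this single step sets the absolute configuration of C6 and, through it, of the whole ring.

The key disconnection cuts both C–O bonds of 6, giving diene 4 and dioxygen 5 in its singlet state. Two bonds, one ring and two cis stereocentres are gained in one step, and no facial selectivity is needed on a symmetrical diene.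

Diene 4 comes from dienone 2 and bis-silyl ether 3 (ketalisation that does not move the double bonds), and 2 from tropone 1 by hydride addition. Ring A is thus bought, not built.

## Alternatives that were turned down

Alternative 1: The bonds cut are C6–C7 of ring A and the lactone C12–O bond, leading back to an open chain with an aldehyde at C6 and a 2-(bromomethyl)acrylate terminus. In the forward step zinc or indium metal inserts at C13, the allyl metal adds through C7 to the aldehyde, and the C6 alkoxide closes the lactone, giving A1 (cis-fused 5-(tert-butyldimethylsilyloxy)-8-(4-methoxybenzyloxy)-6-methyl-3,7-dimethylideneoctahydro-2H-cyclohepta[b]furan-2-one).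
- For it: both rings, C6, C7 and the finished α-methylene lactone arise in one operation through a cyclic transition state that favours the cis lactone. On this point it is stronger than the chosen route, which needs a late hydrogenolysis and methylenation.
- Against it: a seven-membered ring is closed by an intramolecular allylation, with the entropic cost of a medium ring. The relation of C6/C7 to the preset C5, C9 and C10 centres depends on the folding of a flexible chain.
- Against it: the chain needs three stereocentres and a trisubstituted alkene of defined geometry, each made separately.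
- Against it: in A1 C1 is a methylidene beside the lactone methylidene, so turning C1 into the ketone requires telling two similar alkenes apart. The C1 carbinol is still to be made, now with a reactive Michael acceptor in the molecule.
- Comparison: the chosen strategy takes ring A intact from a seven-carbon building block, installs the C6 and C9 oxygens in one step and draws all ring chirality from one catalytic desymmetrisation.

Alternative 2: The bonds cut are C7–C8 (ring A) and C11–C13, leading back to a butenolide (ring B with C6) tethered to a silyl enol ether whose terminus is C8. In the forward step a mild Lewis acid promotes the Mukaiyama–Michael addition of C8 to C7, and the resulting ketene acetal is trapped at C11 by a methyleneiminium salt, giving A2 (cis-fused lactone with the C9 ketone, a C1 spiro-acetonide and a dimethylaminomethyl group on C11).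
- For it: ring B and C6 are preformed, and one cascade sets C7 and C11 and installs a masked methylene that survives later steps. The fully substituted C1 is set in the open chain before cyclisation, which makes it stronger than the chosen route at the centre the chosen route controls least securely.
- Against it: the seven-membered ring must again be closed, here by a bimolecular-type bond formation that competes with desilylation.
- Against it: the C8 enol ether has to be made regioselectively beside an epimerisable C10 and a β-oxygenated C1.
- Against it: the precursor carries C1, C5 and C10 from separate asymmetric steps, and C2 arrives as an acetal-protected CH2O group that needs oxidation and a two-carbon extension with control at C4.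
- Against it: the C9 ketone of A2 poses the same trans-reduction problem as in the chosen route.
- Comparison: the chosen strategy reaches the same oxidation pattern on ring A in far fewer steps and without a medium-ring closure.

Alternative 3: The bond cut is C9–C10, leading back to a cis-disubstituted lactone that carries an aldehyde arm (C8–C9) and an α-bromo ketone (C1, C10). In the forward step a divalent samarium reductant forms the samarium enolate at C10, which adds to the C9 aldehyde and closes ring A, giving A3 (cis-fused 5-hydroxy-8-(4-methoxybenzyloxy)-6-methylhexahydro-2H-cyclohepta[b]furan-2,7(3H)-dione).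
- For it: C9 and C10 are set together in a C–C bond-forming ring closure, and the C9 alcohol/C1 ketone pattern appears directly, without a 1,3-diketone problem. If the aldol gives the anti product, no inversion at C9 is needed; on this point it is stronger than the chosen route.
- Against it: the α-bromo ketone has an α′-alkoxy group at C5, which the same reductant can cleave. The aldolate can revert and erode the new centres, and neither the anti relation C9–OH/C10–Me nor its relation to the lactone is enforced.
- Against it: the lactone template with C5, C6 and C7 needs many steps.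
- Against it: A3 stands where hydroxy ketone 19 stands, so the C1 addition and the methylenation remain to be done exactly as here.
- Comparison: the chosen strategy reaches the stage of 19 from tropone 1 with the ring given and only one asymmetric step.

Key step: step 3

Assumption 1: the quinidine-derived base of step 4 is taken to remove the bridgehead hydrogen on the carbon that becomes C9; if the sense of induction is the opposite one, its quinine-derived pseudoenantiomer (O-acetylcupreine) is used.
Assumption 2: the kinetic methylation of step 6 is taken to occur cis to the C6 silyloxy group; C10 stays epimerisable, and its trans relation to the C9 oxygen is the thermodynamic one once C1 is a ketone (step 12).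

Step 1
Reactants: 1 tropone
Product: 2 cyclohepta-3,5-dien-1-one
Conditions: LiAlH4, Et2O, −10 °C; then H2O
Reagents that add atoms: none
Why: Hydride adds to C2 of tropone (conjugate 1,8-addition) and the aluminium dienolate is protonated at the α-carbon on cold quench, which gives the non-conjugated dienone; this is the known hydride reduction of tropone.

Step 2
Reactants: 2 cyclohepta-3,5-dien-1-one; 3 1,2-bis(trimethylsilyloxy)ethane
Product: 4 1,4-dioxaspiro[4.6]undeca-7,9-diene
Conditions: TMSOTf (cat.), CH2Cl2, −78 °C; pyridine quench
Reagents that add atoms: 1,2-bis(trimethylsilyloxy)ethane (3), C[Si](C)(C)OCCO[Si](C)(C)C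
Why: Noyori ketalisation is aprotic and runs at −78 °C, so the β,γ-unsaturated ketone becomes the dioxolane without migration of the double bonds into conjugation; formation of the strong Si–O–Si bond drives it.

Step 3
Reactants: 4 1,4-dioxaspiro[4.6]undeca-7,9-diene; 5 dioxygen
Product: 6 meso endoperoxide, spiro[1,3-dioxolane-2,3'-[6,7]dioxabicyclo[3.2.2]non[8]ene]
Conditions: O2, tetraphenylporphyrin (cat.), visible light, CH2Cl2, −20 °C
Reagents that add atoms: dioxygen (5), O=O
Why: Triplet-excited tetraphenylporphyrin transfers its energy to dioxygen, and the singlet oxygen adds suprafacially across C6 and C9 of the s-cis diene in a concerted (4+2) cycloaddition, the closest known case being the dye-sensitised photooxygenation of cyclohepta-1,3-diene to its 6,7-dioxabicyclo[3.2.2]nonene. Both C–O bonds form in this one step, which closes the six-membered 1,2-dioxine ring (O, O, C6, C7, C8, C9) by cycloaddition and leaves the C7=C8 alkene. The two new stereocentres C6 and C9 are cis because the peroxide bridge can only span one face of the ring. The twofold axis through C1 and the midpoint of C7–C8 makes the two diene faces equivalent, so the product is one meso compound and no facial selectivity is required. The selectivity that is required is cycloaddition in preference to the ene reaction with the allylic hydrogens on C5 and C10; the ring-enforced cisoid diene, the low temperature and the non-polar solvent favour the cycloaddition, as with the parent diene. The ketal is inert to singlet oxygen and keeps C1 at the ketone level on the symmetry plane. Absolute configuration is deferred to step 4, where a chiral base distinguishes the two enantiotopic bridgehead C–H bonds.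

Step 4
Reactants: 6 meso endoperoxide
Product: 7 (10S)-10-hydroxy-1,4-dioxaspiro[4.6]undec-8-en-7-one (C9 enone, C6 hydroxyl on the lower face)
Conditions: O-acetylcupreidine (10 mol %), CH2Cl2, rt
Reagents that add atoms: none
Why: In the Kornblum–DeLaMare rearrangement the base removes a bridgehead hydrogen antiperiplanar to the weak O–O bond, giving the ketone at that carbon and the alkoxide at the other. A bifunctional cinchona base selects one of the two enantiotopic hydrogens, as known for meso endoperoxides of cyclic 1,3-dienes. This sets C6; the amine is too weak a base to open the β-keto ketal.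

Step 5
Reactants: 7 hydroxy enone
Product: 8 (10S)-10-(triethylsilyloxy)-1,4-dioxaspiro[4.6]undec-8-en-7-one
Conditions: Et3SiCl, imidazole, CH2Cl2, 0 °C
Reagents that add atoms: chlorotriethylsilane, CC[Si](Cl)(CC)CC
Why: Standard silylation of the secondary allylic alcohol under weakly basic conditions removes the acidic O–H before the enolate step.

Step 6
Reactants: 8 silyl ether
Product: 10 (6S,10S)-10-hydroxy-6-methyl-1,4-dioxaspiro[4.6]undec-8-en-7-one, via methylated silyl ether 9 (not isolated)
Conditions: LiN(i-Pr)2, THF, −78 °C; MeI, DMPU, −78 to −60 °C; AcOH quench; then Bu4NF, AcOH, THF, 0 °C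
Reagents that add atoms: iodomethane, CI
Why: Kinetic deprotonation of the enone can only take place at C10 (C8 is vinylic), and the cross-conjugated lithium enolate is methylated there. It is kept at −78 °C because a ketal oxygen is β to it; lithium enolates of oxygen-bridged cycloheptanones with an aligned β-C–O bond are alkylated under such conditions. The methyl is expected to enter cis to the C6 oxygen, on the face away from the pseudo-axial dioxolane oxygen, and buffered fluoride then frees the C6 hydroxyl.

Step 7
Reactants: 10 methylated hydroxy enone; 11 benzyl hydrogen malonate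
Product: 12 benzyl (6S,10S)-6-methyl-7-oxo-1,4-dioxaspiro[4.6]undec-8-en-10-yl malonate
Conditions: DCC, DMAP (cat.), CH2Cl2, 0 °C
Reagents that add atoms: benzyl hydrogen malonate (11), O=C(O)CC(=O)OCc1ccccc1
Why: Steglich esterification of the secondary alcohol attaches the C11–C12 unit to the C6 oxygen as a soft carbon acid under near-neutral conditions.

Step 8
Reactants: 12 malonate
Product: 13 cis-fused keto lactone (C7–C11 bond formed; C9 ketone; C10 methyl lower; C11 benzyl ester; C1 ketal)
Conditions: Cs2CO3 (0.2 equiv), MeCN, 0 °C
Reagents that add atoms: none
Why: Intramolecular Michael addition (5-exo-trig) of the malonate carbanion to C7 of the enone closes ring B. The two-atom tether from the C6 oxygen can only reach the face of C7 on which that oxygen sits, so the ring fusion is cis. C11 is labile and takes the ester to the exo side; a catalytic carbonate base spares the β-keto ketal.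

Step 9
Reactants: 13 keto lactone
Product: 14 C9 alcohol with the hydroxyl on the lower face (cis to the C10 methyl)
Conditions: LiBH(s-Bu)3 (2.2 equiv), THF, −78 °C; aq. NH4Cl
Reagents that add atoms: none
Why: The bulky borohydride attacks the ketone anti to the adjacent C10 methyl and away from the lactone, that is from the upper face, which gives the alcohol cis to the methyl, as with 2-methylcycloalkanones. The first equivalent deprotonates C11–H, and the resulting enolate shields lactone and ester.

Step 10
Reactants: 14 C9 alcohol (lower)
Product: 16 C9 alcohol with the hydroxyl on the upper face (trans to the C10 methyl and to the lactone), via 4-nitrobenzoate 15 (not isolated)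
Conditions: PPh3, DIAD, 4-O2NC6H4CO2H, THF, 0 °C to rt; then NaOMe (1.2 equiv), MeOH, 0 °C; AcOH
Reagents that add atoms: 4-nitrobenzoic acid, O=C(O)c1ccc(cc1)[N+](=O)[O-]
Why: Mitsunobu esterification inverts C9 by SN2 displacement of the oxyphosphonium group; the carboxylate approaches from the open upper face, anti to the leaving group and to the C10 methyl. Methanolysis of the activated aryl ester then frees the alcohol while the C11 enolate protects lactone and benzyl ester.

Step 11
Reactants: 16 C9 alcohol (upper)
Product: 17 C9 benzyl ether
Conditions: BnOC(=NH)CCl3, TfOH (cat.), CH2Cl2–cyclohexane, 0 °C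
Reagents that add atoms: benzyl 2,2,2-trichloroacetimidate, N=C(OCc1ccccc1)C(Cl)(Cl)Cl
Why: Acid-catalysed benzylation with the trichloroacetimidate avoids a base that would alkylate the acidic C11 position. The small, coordinating benzyl ether is chosen for the later addition at C1 and is removed together with the benzyl ester.

Step 12
Reactants: 17 ketal
Product: 18 C1 ketone (C9 benzyl ether, C10 methyl lower, C11 benzyl ester)
Conditions: PPTS, acetone–H2O, 50 °C
Reagents that add atoms: water, O
Why: Mild acid hydrolysis of the dioxolane frees the C1 ketone only now that C9 is an ether, so no 1,3-diketone can form. Any acid-mediated enolisation towards C10 leaves the methyl trans to the C9 benzyloxy group, which is the thermodynamic arrangement.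

Step 13
Reactants: 18 C1 ketone
Product: 19 α-hydroxy ketone with the C5 hydroxyl on the upper face (trans to C6–O)
Conditions: KN(SiMe3)2 (2.1 equiv), THF, −78 °C; 2-(phenylsulfonyl)-3-phenyloxaziridine, −78 °C; aq. NH4Cl
Reagents that add atoms: 2-(phenylsulfonyl)-3-phenyloxaziridine, O=S(=O)(N1OC1c1ccccc1)c1ccccc1
Why: The first equivalent of base forms the stabilised C11 enolate and the second removes a C5 hydrogen kinetically (methylene versus the C10 methine). The more nucleophilic ketone enolate is hydroxylated by the Davis oxaziridine from the upper face, away from the lactone fused below C5/C6. With C11 deprotonated the lactone oxygen is a poor leaving group, which holds back β-elimination from the C5 enolate.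

Step 14
Reactants: 20 (S)-propylene oxide; 21 lithium acetylide–ethylenediamine complex
Product: 22 (S)-pent-4-yn-2-ol
Conditions: LiC≡CH·H2NCH2CH2NH2, DMSO, 0 °C to rt
Reagents that add atoms: lithium acetylide–ethylenediamine complex (21), [Li]C#C.NCCN
Why: The acetylide opens the epoxide by SN2 attack at the unsubstituted carbon, so the stereocentre that becomes C4 is untouched.

Step 15
Reactants: 22 (S)-pent-4-yn-2-ol
Product: 23 (S)-tert-butyldimethyl(pent-4-yn-2-yloxy)silane
Conditions: t-BuMe2SiCl, imidazole, DMF, rt
Reagents that add atoms: tert-butylchlorodimethylsilane, CC(C)(C)[Si](C)(C)Cl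
Why: Standard silylation of the secondary alcohol; the silyl ether lasts to the final step.

Step 16
Reactants: 23 silyl ether of the alkynol
Product: 24 (S)-[(4-bromopent-4-en-2-yl)oxy](tert-butyl)dimethylsilane
Conditions: B-bromo-9-BBN, CH2Cl2, 0 °C; AcOH
Reagents that add atoms: B-bromo-9-borabicyclo[3.3.1]nonane, BrB1C2CCCC1CCC2
Why: Bromoboration of the terminal alkyne places bromine on the internal carbon and boron on the terminal one (cis addition); protonolysis of the C–B bond with acetic acid leaves the 2-bromo-1-alkene.

Step 17
Reactants: 19 α-hydroxy ketone; 24 bromoalkene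
Product: 26 C1,C5-diol carrying the (4S)-4-(tert-butyldimethylsilyloxy)pent-1-en-2-yl group on C1 (chain upper, C1 hydroxyl lower), via alkenylmagnesium bromide 25 (not isolated)
Conditions: 24, Mg, THF; then 19 added to the reagent (3.5 equiv), THF, −78 to −20 °C; aq. NH4Cl
Reagents that add atoms: bromoalkene 24 (delivered as 25), C[C@H](O[Si](C)(C)C(C)(C)C)CC(Br)=C; magnesium (retained only in 25), [Mg]
Why: Chelation-controlled Grignard addition. The magnesium alkoxide of the free C5 hydroxyl chelates the C1 carbonyl and holds C5–O in the carbonyl plane, which places the trans C10 methyl pseudo-axial on the lower face; the reagent, which the C9 benzyloxy oxygen on the upper face can also coordinate, is therefore expected to enter from the upper face and give the C1 hydroxyl trans to C5–O and cis to the methyl. The first two equivalents deprotonate C11–H and the C5 hydroxyl, and the C11 enolate shields lactone and ester.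

Step 18
Reactants: 26 diol; 27 (R)-2-methylbutanoic acid
Product: 28 C5 (R)-2-methylbutanoate (C1 hydroxyl free)
Conditions: DCC, DMAP (cat.), CH2Cl2, 0 °C to rt
Reagents that add atoms: (R)-2-methylbutanoic acid (27), CC[C@@H](C)C(=O)O
Why: Steglich esterification acylates the secondary C5 hydroxyl and leaves the tertiary C1 hydroxyl untouched; carbodiimide activation with catalytic DMAP does not pass through a ketene, so the α-centre of the acid is kept.

Step 19
Reactants: 28 alkene
Product: 29 C2 ketone (tertiary α-ketol at C1–C2)
Conditions: O3, CH2Cl2, −78 °C (indicator end point); PPh3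
Reagents that add atoms: ozone, [O-][O+]=O
Why: Ozonolysis cleaves the only alkene, a 1,1-disubstituted one, to the ketone and formaldehyde; reductive work-up at low temperature keeps the α-ketol and the benzyl groups intact.

Step 20
Reactants: 29 benzyl ester and benzyl ether
Product: 31 α-methylene lactone with the C4 silyl ether (C9 and C1 hydroxyls free), via carboxylic acid 30 (not isolated)
Conditions: H2, Pd(OH)2/C, EtOAc, rt; filter; then 37% aq. CH2O, Et2NH, NaOAc, AcOH, rt to 50 °C
Reagents that add atoms: formaldehyde, C=O
Why: Hydrogenolysis removes both benzyl groups and gives the C11 carboxy lactone. Its Mannich reaction with formaldehyde and diethylamine is followed by loss of CO2 and the amine (decarboxylative methylenation of malonic half-esters), which forms C11=C13 without a strong base; the ketone reacts much more slowly than the malonic acid.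

Step 21
Reactants: 31 silyl ether
Product: 32 target, (3aS,5R,6S,7S,8S,8aR)-5,7-dihydroxy-7-[(3S)-3-hydroxybutanoyl]-6-methyl-3-methylidene-2-oxooctahydro-2H-cyclohepta[b]furan-8-yl (2R)-2-methylbutanoate
Conditions: HF·pyridine, pyridine, THF, 0 °C to rt
Reagents that add atoms: none
Why: Buffered fluoride cleaves the secondary silyl ether under mildly acidic conditions, which the methylene lactone, the α-ketol and the β-hydroxy ketone tolerate; no base is present that could cause retro-aldol cleavage or acyl migration.

Compound list

1 | tropone (cyclohepta-2,4,6-trien-1-one) | O=C1C=CC=CC=C1 | starting material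
2 | cyclohepta-3,5-dien-1-one | O=C1CC=CC=CC1 | intermediate
3 | 1,2-bis(trimethylsilyloxy)ethane | C[Si](C)(C)OCCO[Si](C)(C)C | starting material
4 | 1,4-dioxaspiro[4.6]undeca-7,9-diene | C1COC2(O1)CC=CC=CC2 | intermediate
5 | dioxygen | O=O | starting material
6 | meso endoperoxide, spiro[1,3-dioxolane-2,3'-[6,7]dioxabicyclo[3.2.2]non[8]ene] | C1COC2(O1)C[C@H]3C=C[C@@H](C2)OO3 | intermediate
7 | (10S)-10-hydroxy-1,4-dioxaspiro[4.6]undec-8-en-7-one | O=C1C=C[C@@H](O)CC2(C1)OCCO2 | intermediate
8 | (10S)-10-(triethylsilyloxy)-1,4-dioxaspiro[4.6]undec-8-en-7-one | O=C1C=C[C@@H](O[Si](CC)(CC)CC)CC2(C1)OCCO2 | intermediate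
9 | (6S,10S)-6-methyl-10-(triethylsilyloxy)-1,4-dioxaspiro[4.6]undec-8-en-7-one | O=C1C=C[C@@H](O[Si](CC)(CC)CC)CC2(OCCO2)[C@H]1C | intermediate
10 | (6S,10S)-10-hydroxy-6-methyl-1,4-dioxaspiro[4.6]undec-8-en-7-one | O=C1C=C[C@@H](O)CC2(OCCO2)[C@H]1C | intermediate
11 | benzyl hydrogen malonate | O=C(O)CC(=O)OCc1ccccc1 | starting material
12 | benzyl (6S,10S)-6-methyl-7-oxo-1,4-dioxaspiro[4.6]undec-8-en-10-yl malonate | O=C1C=C[C@@H](OC(=O)CC(=O)OCc3ccccc3)CC2(OCCO2)[C@H]1C | intermediate
13 | cis-fused keto lactone: benzyl 6-methyl-2,5-dioxooctahydrospiro[cyclohepta[b]furan-7,2'-[1,3]dioxolane]-3-carboxylate (C9 ketone; C10 methyl lower; C11 ester trans to C8) | O=C(OCc3ccccc3)[C@@H]1C(=O)O[C@@H]2[C@H]1CC(=O)[C@H](C)C4(OCCO4)C2 | intermediate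
14 | C9 alcohol of 13 with the hydroxyl on the lower face (cis to the C10 methyl) | O=C(OCc3ccccc3)[C@@H]1C(=O)O[C@@H]2[C@H]1C[C@H](O)[C@H](C)C4(OCCO4)C2 | intermediate
15 | C9 4-nitrobenzoate with the oxygen on the upper face | O=C(OCc3ccccc3)[C@@H]1C(=O)O[C@@H]2[C@H]1C[C@@H](OC(=O)c5ccc(cc5)[N+](=O)[O-])[C@H](C)C4(OCCO4)C2 | intermediate
16 | C9 alcohol with the hydroxyl on the upper face (trans to the C10 methyl) | O=C(OCc3ccccc3)[C@@H]1C(=O)O[C@@H]2[C@H]1C[C@@H](O)[C@H](C)C4(OCCO4)C2 | intermediate
17 | C9 benzyl ether of 16 | O=C(OCc3ccccc3)[C@@H]1C(=O)O[C@@H]2[C@H]1C[C@@H](OCc5ccccc5)[C@H](C)C4(OCCO4)C2 | intermediate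
18 | benzyl 5-(benzyloxy)-6-methyl-2,7-dioxooctahydro-2H-cyclohepta[b]furan-3-carboxylate (C1 ketone) | O=C(OCc3ccccc3)[C@@H]1C(=O)O[C@@H]2[C@H]1C[C@@H](OCc5ccccc5)[C@H](C)C(=O)C2 | intermediate
19 | benzyl 5-(benzyloxy)-8-hydroxy-6-methyl-2,7-dioxooctahydro-2H-cyclohepta[b]furan-3-carboxylate (C5 hydroxyl upper) | O=C(OCc3ccccc3)[C@@H]1C(=O)O[C@@H]2[C@H]1C[C@@H](OCc5ccccc5)[C@H](C)C(=O)[C@H]2O | intermediate
20 | (S)-propylene oxide ((S)-2-methyloxirane) | C[C@H]1CO1 | starting material
21 | lithium acetylide–ethylenediamine complex | [Li]C#C.NCCN | starting material
22 | (S)-pent-4-yn-2-ol | C[C@H](O)CC#C | intermediate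
23 | (S)-tert-butyldimethyl(pent-4-yn-2-yloxy)silane | C[C@H](O[Si](C)(C)C(C)(C)C)CC#C | intermediate
24 | (S)-[(4-bromopent-4-en-2-yl)oxy](tert-butyl)dimethylsilane | C[C@H](O[Si](C)(C)C(C)(C)C)CC(Br)=C | intermediate
25 | [(4S)-4-(tert-butyldimethylsilyloxy)pent-1-en-2-yl]magnesium bromide | C[C@H](O[Si](C)(C)C(C)(C)C)CC(=C)[Mg]Br | intermediate
26 | C1,C5-diol: C1 carries the (4S)-4-(tert-butyldimethylsilyloxy)pent-1-en-2-yl group (upper) and a hydroxyl (lower); C5 hydroxyl upper; C9 benzyl ether; C11 benzyl ester | O=C(OCc3ccccc3)[C@@H]1C(=O)O[C@@H]2[C@H]1C[C@@H](OCc5ccccc5)[C@H](C)[C@@](O)(C(=C)C[C@H](C)O[Si](C)(C)C(C)(C)C)[C@H]2O | intermediate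
27 | (R)-2-methylbutanoic acid | CC[C@@H](C)C(=O)O | starting material
28 | C5 (R)-2-methylbutanoate of 26 | O=C(OCc3ccccc3)[C@@H]1C(=O)O[C@@H]2[C@H]1C[C@@H](OCc5ccccc5)[C@H](C)[C@@](O)(C(=C)C[C@H](C)O[Si](C)(C)C(C)(C)C)[C@H]2OC(=O)[C@H](C)CC | intermediate
29 | C2 ketone from 28 (C9 benzyl ether; C11 benzyl ester; C4 silyl ether) | O=C(OCc3ccccc3)[C@@H]1C(=O)O[C@@H]2[C@H]1C[C@@H](OCc5ccccc5)[C@H](C)[C@@](O)(C(=O)C[C@H](C)O[Si](C)(C)C(C)(C)C)[C@H]2OC(=O)[C@H](C)CC | intermediate
30 | C11 carboxylic acid with free C9 hydroxyl (C4 silyl ether) | OC(=O)[C@@H]1C(=O)O[C@@H]2[C@H]1C[C@@H](O)[C@H](C)[C@@](O)(C(=O)C[C@H](C)O[Si](C)(C)C(C)(C)C)[C@H]2OC(=O)[C@H](C)CC | intermediate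
31 | C4 tert-butyldimethylsilyl ether of the target | C=C1C(=O)O[C@@H]2[C@H]1C[C@@H](O)[C@H](C)[C@@](O)(C(=O)C[C@H](C)O[Si](C)(C)C(C)(C)C)[C@H]2OC(=O)[C@H](C)CC | intermediate
32 | (3aS,5R,6S,7S,8S,8aR)-5,7-dihydroxy-7-[(3S)-3-hydroxybutanoyl]-6-methyl-3-methylidene-2-oxooctahydro-2H-cyclohepta[b]furan-8-yl (2R)-2-methylbutanoate | C=C1C(=O)O[C@@H]2[C@H]1C[C@@H](O)[C@H](C)[C@@](O)(C(=O)C[C@H](C)O)[C@H]2OC(=O)[C@H](C)CC | target

Total step count: 21. Longest linear sequence: 18 steps (steps 1–13 and 17–21); the side-chain reagent 24 takes 3 steps (14–16).

Steps least certain to work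

Step 3 (key step). The photooxygenation may be diverted into the ene reaction at the allylic C5/C10 hydrogens, or the strained peroxide may decompose on handling, since the O–O bond is weak and the neighbouring ketal is acid-labile. Fallback, from 4 to 7, without a peroxide: Pd(OAc)2-catalysed (divalent palladium) cis-1,4-diacetoxylation of diene 4 (benzoquinone, MnO2, LiOAc, catalytic LiCl, AcOH) gives the meso cis-diacetate F1. Lipase-mediated hydrolysis of one enantiotopic acetate in pH 7 buffer gives the monoacetate F2. Oxidation of the free allylic alcohol with MnO2 gives the acetoxy enone F3, and brief methanolysis (K2CO3, MeOH, 0 °C) rejoins the route at 7.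

Step 17. The reagent may enter from the lower face, anti to the C5 oxygen, which is the usual sense for α-oxygenated cycloalkanones, and so give the wrong configuration at C1; enolisation of the hindered ketone may also compete with addition. Fallback, from 19 to 29, which puts the carbon in first and delivers the oxygen second, so that attack anti to the upper-face oxygens becomes the desired sense:
- Silylation (Et3SiOTf, 2,6-lutidine) gives the C5 triethylsilyl ether F4.
- Wittig olefination with the γ-oxido ylide made from Ph3P=CH2, (S)-propylene oxide 20 and n-BuLi gives the exocyclic alkene F5 (C1=C2, free C4 hydroxyl, geometry immaterial).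
- Silylation (t-BuMe2SiCl, imidazole) gives the bis-silyl ether F6.
- Dihydroxylation with OsO4/NMO from the lower face, away from the C5 and C9 oxygens, gives the C1,C2-diol F7.
- Dess–Martin oxidation of the secondary C2 alcohol gives the α-hydroxy ketone F8.
- Buffered HF·pyridine removes the triethylsilyl group to give the diol ketone F9, which is acylated with 27 as in step 18 and rejoins the route at 29.

Step 6. The C10 enolate may expel a ketal oxygen (E1cB opening of the dioxolane, driven further towards a tropone), and the facial selectivity of the methylation is not enforced. Fallback, from 8 to 10, in which no free C10 enolate persists: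
- Deprotonation in the presence of the silylating agent (LiN(i-Pr)2, Me3SiCl, THF, −78 °C) traps the enolate at once as the trimethylsilyl dienol ether F10.
- Simmons–Smith cyclopropanation (Et2Zn, CH2I2) of the electron-rich enol ether double bond gives the siloxycyclopropane F11.
- Fluoride followed by methanolic K2CO3 at 0 °C opens the cyclopropanol towards its methylene carbon, which becomes the C10 methyl, and removes the triethylsilyl group, so that the route is rejoined at 10.

Step 13. The C5 enolate may eliminate the lactone oxygen (β-elimination that opens ring B). The oxidant may also attack the C11 enolate, or that enolate may add to the C1 ketone. Fallback, from 18 to 19: double deprotonation in the presence of Me3SiCl (LiN(SiMe3)2, THF, −78 °C) gives the bis(trimethylsilyl) derivative F12 (C1=C5 enol ether and C11=C12 ketene acetal) with no lasting enolate. One equivalent of dimethyldioxirane epoxidises the more electron-rich C1=C5 enol ether from the upper face (Rubottom oxidation), and mild acid work-up returns 19.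

Step 10 (with step 9). Activation of the hindered C9 carbinol may end in E2 elimination towards C9=C10 instead of substitution, and the outcome of step 9 depends on the C10 configuration inherited from step 6. Fallback, from 13 to 16 in one operation and independent of substrate bias: reagent-controlled Corey–Bakshi–Shibata reduction of ketone 13 with the (S)-oxazaborolidine and catecholborane in toluene at −40 °C. The catalyst treats the branched C10 side as the large group and delivers hydride to give the upper-face alcohol directly; no new compound is involved.

Further compounds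

F0 | step 10 | none | none
F1 | step 3 | meso cis-diacetate, cis-7,10-diacetoxy-1,4-dioxaspiro[4.6]undec-8-ene | CC(=O)O[C@H]1C=C[C@@H](OC(C)=O)CC2(C1)OCCO2
F2 | step 3 | monoacetate, cis-10-acetoxy-1,4-dioxaspiro[4.6]undec-8-en-7-ol (acetate on the carbon that becomes C6) | O[C@H]1C=C[C@@H](OC(C)=O)CC2(C1)OCCO2
F3 | step 3 | acetoxy enone, (10S)-10-acetoxy-1,4-dioxaspiro[4.6]undec-8-en-7-one | O=C1C=C[C@@H](OC(C)=O)CC2(C1)OCCO2
F4 | step 17 | C5 triethylsilyl ether of 19 | O=C(OCc3ccccc3)[C@@H]1C(=O)O[C@@H]2[C@H]1C[C@@H](OCc5ccccc5)[C@H](C)C(=O)[C@H]2O[Si](CC)(CC)CC
F5 | step 17 | exocyclic alkene C1=C2 with free (S)-C4 hydroxyl | O=C(OCc3ccccc3)[C@@H]1C(=O)O[C@@H]2[C@H]1C[C@@H](OCc5ccccc5)[C@H](C)C(=CC[C@H](C)O)[C@H]2O[Si](CC)(CC)CC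
F6 | step 17 | bis-silyl ether of the exocyclic alkene (C4 tert-butyldimethylsilyl, C5 triethylsilyl) | O=C(OCc3ccccc3)[C@@H]1C(=O)O[C@@H]2[C@H]1C[C@@H](OCc5ccccc5)[C@H](C)C(=CC[C@H](C)O[Si](C)(C)C(C)(C)C)[C@H]2O[Si](CC)(CC)CC
F7 | step 17 | C1,C2-diol (C1 hydroxyl lower) | O=C(OCc3ccccc3)[C@@H]1C(=O)O[C@@H]2[C@H]1C[C@@H](OCc5ccccc5)[C@H](C)[C@@](O)(C(O)C[C@H](C)O[Si](C)(C)C(C)(C)C)[C@H]2O[Si](CC)(CC)CC
F8 | step 17 | α-hydroxy ketone with C5 triethylsilyl ether | O=C(OCc3ccccc3)[C@@H]1C(=O)O[C@@H]2[C@H]1C[C@@H](OCc5ccccc5)[C@H](C)[C@@](O)(C(=O)C[C@H](C)O[Si](C)(C)C(C)(C)C)[C@H]2O[Si](CC)(CC)CC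
F9 | step 17 | diol ketone with free C5 hydroxyl | O=C(OCc3ccccc3)[C@@H]1C(=O)O[C@@H]2[C@H]1C[C@@H](OCc5ccccc5)[C@H](C)[C@@](O)(C(=O)C[C@H](C)O[Si](C)(C)C(C)(C)C)[C@H]2O
F10 | step 6 | trimethylsilyl dienol ether of 8 | C[Si](C)(C)OC1=CC2(OCCO2)C[C@H](O[Si](CC)(CC)CC)C=C1
F11 | step 6 | siloxycyclopropane (C9–C10 bridged by CH2 on the lower face) | C[Si](C)(C)O[C@@]12C[C@@H]1C3(OCCO3)C[C@H](O[Si](CC)(CC)CC)C=C2
F12 | step 13 | bis(trimethylsilyl) derivative of 18 (C1=C5 enol ether and C11=C12 ketene acetal) | O=C(OCc1ccccc1)C1=C(O[Si](C)(C)C)O[C@@H]2[C@H]1C[C@@H](OCc3ccccc3)[C@H](C)C(O[Si](C)(C)C)=C2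
A1 | alternative 1 | cis-fused 5-(tert-butyldimethylsilyloxy)-8-(4-methoxybenzyloxy)-6-methyl-3,7-dimethylideneoctahydro-2H-cyclohepta[b]furan-2-one | C=C1C(=O)O[C@@H]2[C@H]1C[C@@H](O[Si](C)(C)C(C)(C)C)[C@H](C)C(=C)[C@H]2OCc1ccc(OC)cc1
A2 | alternative 2 | cis-fused lactone with the C9 ketone, a C1 spiro-acetonide, a C5 4-methoxybenzyl ether and a dimethylaminomethyl group on C11 | CN(C)C[C@@H]1C(=O)O[C@@H]2[C@H]1CC(=O)[C@H](C)[C@]3(OC(C)(C)OC3)[C@H]2OCc2ccc(OC)cc2
A3 | alternative 3 | cis-fused 5-hydroxy-8-(4-methoxybenzyloxy)-6-methylhexahydro-2H-cyclohepta[b]furan-2,7(3H)-dione | O=C1O[C@@H]2[C@H](C1)C[C@@H](O)[C@H](C)C(=O)[C@H]2OCc1ccc(OC)cc1
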